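**Strategy.** The plan cuts the C1–C11 bond of the seven-membered ring. The step uses one structural fact: gem-dimethyl C11 lies between cyclobutane carbon C10 (ring C4–C5–C10–C9) and carbinol C1, and the lone hydrogen on C10 points to the open outer face, so C10–H and C1–C11 can both come from an exocyclic C10=C11 alkene. Hydrogen-atom transfer to C10 gives the tertiary C11 radical, chromium makes it nucleophilic, and attack on the C1 aldehyde closes the ring, fixing C10, C11 and C1 at once. The precursor is a 6-isopropylidenebicyclo[3.1.1]heptan-2-one whose methyl-bearing bridge carbon C4 carries an (S)-2-benzoyloxy-3-oxopropyl chain.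

Key step: step 8

**Remarks**

- Atom numbers (used for all bicyclic and tricyclic compounds): C1 = carbinol carbon that ends as the angelate; C2 = carbinol carbon that ends as the 2-methylbutanoate; C3 = CH2; C4 = quaternary carbon with a methyl group; C5 = bridgehead CH; C6–C7–C8 = three-carbon bridge (target: C6 ketone, C7=C8 alkene, methyl on C8); C9 = second bridgehead CH; C10 = cyclobutane carbon bonded to C11; C11 = carbon with two methyl groups. Cyclobutane = C4, C5, C10, C9. "Inner" = the face of C4 or C10 turned toward the other; "outer" = the face turned toward the C6–C8 bridge.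
- Design of the precursor: the C2 oxygen is carried as a benzoate, not as a benzyl-type ether. It comes in one catalytic step, offers no weak benzylic C–H bond to the C11 radical, and activates the aldehyde toward a hindered alkylchromium. C8 stays a ketone through the key step, because a less substituted alkene there would take the hydrogen atom first.
- Assumption: the (2S,5S)-auxiliary is taken to give the enantiomer drawn, on the steric model in which the methyl-bearing alkene terminus closes on the side of the keteniminium where the nearby pyrrolidine α-carbon presents hydrogen. If induction runs the other way, the (2R,5R)-amine is used with no other change.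

**Route**

Step 1
Reactants: 1 (2E,6E)-farnesol
Product: 2 (2E,6E)-farnesal
Conditions: MnO2 (activated), CH2Cl2, rt
Reagents that add atoms: none
Why: Allylic alcohol oxidation on activated MnO2 should stop at the conjugated aldehyde and leave the isolated alkenes and the 2E geometry untouched.

Step 2
Reactants: 2 (2E,6E)-farnesal
Product: 3 (2E,6E)-farnesoic acid
Conditions: NaClO2, NaH2PO4, 2-methyl-2-butene, t-BuOH/H2O, rt
Reagents that add atoms: sodium chlorite, [Na+].[O-]Cl=O
Why: Pinnick oxidation converts the enal into the acid under buffered conditions, the 2-methyl-2-butene scavenging hypochlorous acid so that the trisubstituted alkenes survive.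

Step 3
Reactants: 3 (2E,6E)-farnesoic acid; 4 (2S,5S)-2,5-dimethylpyrrolidine
Product: 6 (2E,6E)-1-[(2S,5S)-2,5-dimethylpyrrolidin-1-yl]-3,7,11-trimethyldodeca-2,6,10-trien-1-one, via (2E,6E)-farnesoyl chloride 5 (not isolated)
Conditions: (COCl)2, DMF (cat.), CH2Cl2, 0 °C; then 4, Et3N, CH2Cl2, 0 °C to rt
Reagents that add atoms: none
Why: Amide formation through the acid chloride is the standard acylation of a hindered secondary amine, and any 2E/2Z drift is harmless because this alkene is consumed in step 4.

Step 4
Reactants: 6 (2E,6E)-1-[(2S,5S)-2,5-dimethylpyrrolidin-1-yl]-3,7,11-trimethyldodeca-2,6,10-trien-1-one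
Product: 9 (1R,5S,7S)-7-methyl-2-methylidene-7-(4-methylpent-3-en-1-yl)bicyclo[3.1.1]heptan-6-one, via vinylketeniminium triflate 7 (not isolated), via cyclobutaniminium triflate 8 (not isolated)
Conditions: Tf2O, 2,4,6-collidine, ClCH2CH2Cl, 0 °C to 80 °C; then aq. NaHCO3, 80 °C
Reagents that add atoms: water, O
Why: Intramolecular keteniminium–alkene [2+2] cycloaddition: O-triflation and vinylogous deprotonation give the vinylketeniminium ion, whose electrophilic carbon (C10) bonds to the CH end of the 6,7-alkene while its α-carbon (C9) closes on the methyl-bearing end (crossed mode, as with the corresponding vinylketene); the E-alkene places the chain on the inner face of C4, the C2-symmetric pyrrolidine differentiates the two faces and so sets C4, C5 and C9, and hydrolysis of the iminium salt frees the ketone.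

Step 5
Reactants: 9 (1R,5S,7S)-7-methyl-2-methylidene-7-(4-methylpent-3-en-1-yl)bicyclo[3.1.1]heptan-6-one; 10 isopropyltriphenylphosphonium iodide
Product: 12 7-methyl-2-methylidene-7-(4-methylpent-3-en-1-yl)-6-(propan-2-ylidene)bicyclo[3.1.1]heptane, via isopropylidenetriphenylphosphorane 11 (not isolated)
Conditions: 10, n-BuLi, THF, 0 °C; then 9, 0 °C to 65 °C
Reagents that add atoms: none
Why: Wittig olefination with the non-stabilised isopropylidene ylide should convert the strained cyclobutanone, which cannot enolise because both α-carbons are bridgeheads and which is the only carbonyl group present, into the tetrasubstituted C10=C11 alkene.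

Step 6
Reactants: 12 7-methyl-2-methylidene-7-(4-methylpent-3-en-1-yl)-6-(propan-2-ylidene)bicyclo[3.1.1]heptane
Product: 14 3-[7-methyl-2-oxo-6-(propan-2-ylidene)bicyclo[3.1.1]heptan-7-yl]propanal, via tetraol 13 (not isolated)
Conditions: OsO4 (2 mol %), NMO (2.2 equiv), acetone/H2O, 0 °C to rt; then NaIO4, rt
Reagents that add atoms: osmium tetroxide, O=[Os](=O)(=O)=O (carrier of the oxygen atoms); N-methylmorpholine N-oxide, C[N+]1([O-])CCOCC1 (their net source)
Why: Upjohn dihydroxylation followed by periodate glycol cleavage should cut the 1,1-disubstituted and the trisubstituted alkene, whereas the tetrasubstituted alkylidenecyclobutane, flanked by two bridgeheads and covered on its inner face by the C3 chain, is too hindered to form an osmate ester under catalytic conditions.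

Step 7
Reactants: 14 3-[7-methyl-2-oxo-6-(propan-2-ylidene)bicyclo[3.1.1]heptan-7-yl]propanal
Product: 15 (2S)-1-oxo-3-[7-methyl-2-oxo-6-(propan-2-ylidene)bicyclo[3.1.1]heptan-7-yl]propan-2-yl benzoate
Conditions: (S)-2-(triphenylmethyl)pyrrolidine (10 mol %), (PhCO2)2, hydroquinone (10 mol %), THF, 0 °C
Reagents that add atoms: dibenzoyl peroxide, O=C(OOC(=O)c1ccccc1)c1ccccc1
Why: Enamine-catalysed α-benzoyloxylation of the aldehyde, in which the peroxide attacks the anti enamine on the face remote from the trityl group of the (S)-catalyst and should thereby set C2 as S, the hindered ketone forming no enamine in competition.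

Step 8
Reactants: 15 (2S)-1-oxo-3-[7-methyl-2-oxo-6-(propan-2-ylidene)bicyclo[3.1.1]heptan-7-yl]propan-2-yl benzoate
Product: 17 tricyclic alcohol (C1 hydroxyl; C2 benzoate; C8 ketone), via tertiary alkylchromium dichloride 16 (not isolated)
Conditions: Co(salen) (20 mol %; salen = N,N'-bis(3,5-di-tert-butylsalicylidene)ethylenediamine dianion), N-fluoro-2,4,6-trimethylpyridinium triflate (20 mol %), CrCl3·3THF (1.5 equiv), Ph(i-PrO)SiH2 (3 equiv), THF, 0.005 M, slow addition of 15, rt; aq. NH4Cl
Reagents that add atoms: none
Why: Proposed new method: trivalent cobalt hydride (from Co(salen), the N-fluoropyridinium salt and the silane) should transfer a hydrogen atom to C10 of the isopropylidenecyclobutane, giving the tertiary C11 radical and divalent cobalt; electron exchange between divalent cobalt and trivalent chromium then supplies divalent chromium, which traps the radical as tertiary alkylchromium 16, and this adds to the C1 aldehyde in a radical–polar crossover that is redox-neutral overall. The closest known reaction type is the intermolecular cobalt-hydride/chromium coupling of mono- and 1,1-disubstituted alkenes with aldehydes, backed by Nozaki–Hiyama–Kishi additions of alkylchromium reagents; the tetrasubstituted alkene and the ring closure are the new elements. The seven-membered ring (C1, C2, C3, C4, C9, C10, C11) closes in a 7-exo-trig mode, the carbonyl bond lying outside the ring being formed. C10 is fixed by hydrogen delivery to the outer face, the inner face being covered by the C3 chain on C4, which leaves C11 on the inner face next to that chain; C1 is fixed by the existing C2 benzoate through a ring transition state that holds both oxygens pseudo-equatorial and so gives the trans-1,2 relationship. The step needs hydrogen transfer to C10 and not C11 (secured by release of alkylidenecyclobutane strain and by formation of an open tertiary radical instead of a cyclobutyl one) and addition to the aldehyde and not the C8 ketone (secured by the aldehyde preference of organochromium reagents and by distance). A radical with C11 on the outer face cannot reach C1 and can revert by handing its hydrogen back to cobalt, so only the productive isomer is drained.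

Step 9
Reactants: 17 tricyclic alcohol (C1 hydroxyl; C2 benzoate; C8 ketone)
Product: 18 tricyclic dibenzoate (C1 and C2 benzoates; C8 ketone)
Conditions: BzCl, DMAP, pyridine, 50 °C
Reagents that add atoms: benzoyl chloride, O=C(Cl)c1ccccc1
Why: DMAP-catalysed acylation caps the hindered C1 hydroxyl as a second benzoate (no α-hydrogen, stable to amide bases and oxidants), and any material whose benzoate moved from O2 to O1 in step 8 converges on the same diester.

Step 10
Reactants: 18 tricyclic dibenzoate (C1 and C2 benzoates; C8 ketone)
Product: 20 C7=C8 enol triflate, via potassium enolate 19 (not isolated)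
Conditions: KN(SiMe3)2, THF, −78 °C; then PhNTf2, −78 °C to 0 °C
Reagents that add atoms: N-phenylbis(trifluoromethanesulfonimide), O=S(=O)(N(c1ccccc1)S(=O)(=O)C(F)(F)F)C(F)(F)F
Why: Enolate O-sulfonylation: deprotonation can only occur at C7 because C9 is a bridgehead, so trapping the enolate should give the C7=C8 enol triflate regiospecifically.

Step 11
Reactants: 20 C7=C8 enol triflate
Product: 21 C8-methyl C7=C8 alkene dibenzoate
Conditions: MeZnCl, Pd(PPh3)4 (5 mol %), THF, 50 °C
Reagents that add atoms: methylzinc chloride, C[Zn]Cl
Why: Negishi coupling of the alkenyl triflate puts the methyl group on C8 with the alkene fixed at C7=C8, under conditions that leave the benzoates untouched.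

Step 12
Reactants: 21 C8-methyl C7=C8 alkene dibenzoate
Product: 22 enone dibenzoate (C6 ketone; C7=C8)
Conditions: CrO3, 3,5-dimethylpyrazole, CH2Cl2, −20 °C
Reagents that add atoms: chromium trioxide, O=[Cr](=O)=O
Why: Allylic oxidation with the CrO3–3,5-dimethylpyrazole complex should turn the ring methylene C6 into the ketone, as in the oxidation of α-pinene-type alkenes to verbenone-type enones, the other allylic positions being a bridgehead CH and a methyl group.

Step 13
Reactants: 22 enone dibenzoate (C6 ketone; C7=C8)
Product: 23 enone diol (C1 and C2 hydroxyls)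
Conditions: K2CO3, MeOH, 40 °C
Reagents that add atoms: none
Why: Base-mediated transesterification with methanol removes both benzoates, and the β,β-disubstituted enone has no epimerisable centre because its α'-carbon C5 is a bridgehead.

Step 14
Reactants: 23 enone diol (C1 and C2 hydroxyls); 24 (S)-2-methylbutanoic acid
Product: 25 C2 (S)-2-methylbutanoate with free C1 hydroxyl
Conditions: 24, EDC·HCl, DMAP (cat.), CH2Cl2, 0 °C
Reagents that add atoms: none
Why: Steglich-type carbodiimide esterification at low temperature should acylate the unhindered C2 hydroxyl in preference to the neopentyl C1 hydroxyl next to C11, and the mild conditions preserve the α-stereocentre of the acid.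

Step 15
Reactants: 25 C2 (S)-2-methylbutanoate with free C1 hydroxyl; 26 angelic acid
Product: 28 target diester (CNP0323606.1), via angelic 2,4,6-trichlorobenzoic anhydride 27 (not isolated)
Conditions: 26, 2,4,6-trichlorobenzoyl chloride, Et3N, toluene, rt; then 25, toluene, 80 °C
Reagents that add atoms: none
Why: Yamaguchi-type mixed-anhydride esterification without a nucleophilic catalyst is the established way to acylate hindered alcohols with angelic acid while keeping the Z geometry, the alcohol attacking the unhindered angeloyl carbonyl of the anhydride.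

**Compound list**

1 | (2E,6E)-farnesol | CC(C)=CCC/C(C)=C/CC/C(C)=C/CO | starting material
2 | (2E,6E)-farnesal | CC(C)=CCC/C(C)=C/CC/C(C)=C/C=O | intermediate
3 | (2E,6E)-farnesoic acid | CC(C)=CCC/C(C)=C/CC/C(C)=C/C(=O)O | intermediate
4 | (2S,5S)-2,5-dimethylpyrrolidine (trans, C2-symmetric auxiliary) | C[C@H]1CC[C@H](C)N1 | starting material
5 | (2E,6E)-farnesoyl chloride | CC(C)=CCC/C(C)=C/CC/C(C)=C/C(=O)Cl | intermediate (not isolated)
6 | (2E,6E)-1-[(2S,5S)-2,5-dimethylpyrrolidin-1-yl]-3,7,11-trimethyldodeca-2,6,10-trien-1-one | CC(C)=CCC/C(C)=C/CC/C(C)=C/C(=O)N1[C@@H](C)CC[C@@H]1C | intermediate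
7 | vinylketeniminium triflate: (6E)-N-(7,11-dimethyl-3-methylidenedodeca-1,6,10-trien-1-ylidene)-(2S,5S)-2,5-dimethylpyrrolidinium triflate | C=C(CC/C=C(\C)CCC=C(C)C)C=C=[N+]1[C@@H](C)CC[C@@H]1C.[O-]S(=O)(=O)C(F)(F)F | intermediate (not isolated)
8 | cyclobutaniminium triflate: iminium salt of ketone 9 with amine 4 at C10 | CC(C)=CCC[C@@]2(C)[C@@H]3CCC(=C)[C@H]2C3=[N+]4[C@@H](C)CC[C@@H]4C.[O-]S(=O)(=O)C(F)(F)F | intermediate (not isolated)
9 | (1R,5S,7S)-7-methyl-2-methylidene-7-(4-methylpent-3-en-1-yl)bicyclo[3.1.1]heptan-6-one (side chain on the inner face of C4, methyl outer) | CC(C)=CCC[C@@]2(C)[C@@H]3CCC(=C)[C@H]2C3=O | intermediate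
10 | isopropyltriphenylphosphonium iodide | CC(C)[P+](c1ccccc1)(c1ccccc1)c1ccccc1.[I-] | starting material
11 | isopropylidenetriphenylphosphorane | CC(C)=P(c1ccccc1)(c1ccccc1)c1ccccc1 | intermediate (not isolated)
12 | 7-methyl-2-methylidene-7-(4-methylpent-3-en-1-yl)-6-(propan-2-ylidene)bicyclo[3.1.1]heptane (ring stereocentres as in 9) | CC(C)=CCC[C@@]2(C)[C@@H]3CCC(=C)[C@H]2C3=C(C)C | intermediate
13 | tetraol: C8 bears OH and CH2OH, the chain ends in CH(OH)–C(OH)Me2 (the new carbinol centres are not defined and are lost in the cleavage) | CC(C)(O)C(O)CC[C@@]2(C)[C@@H]3CCC(O)(CO)[C@H]2C3=C(C)C | intermediate (not isolated)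
14 | 3-[7-methyl-2-oxo-6-(propan-2-ylidene)bicyclo[3.1.1]heptan-7-yl]propanal (ring stereocentres as in 9) | O=CCC[C@@]2(C)[C@@H]3CCC(=O)[C@H]2C3=C(C)C | intermediate
15 | (2S)-1-oxo-3-[7-methyl-2-oxo-6-(propan-2-ylidene)bicyclo[3.1.1]heptan-7-yl]propan-2-yl benzoate (key-step precursor) | O=C[C@@H](OC(=O)c1ccccc1)C[C@@]2(C)[C@@H]3CCC(=O)[C@H]2C3=C(C)C | intermediate
16 | tertiary alkylchromium dichloride: C11 bears CrCl2 (solvent ligands omitted), H on C10 outer, aldehyde still open | O=C[C@@H](OC(=O)c1ccccc1)C[C@@]2(C)[C@@H]3CCC(=O)[C@H]2[C@@H]3C(C)(C)[Cr](Cl)Cl | intermediate (not isolated)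
17 | tricyclic alcohol (key-step product): (1S)-hydroxyl, (2S)-benzoate trans to it, C8 ketone, gem-dimethyl C11, H on C10 outer | O[C@@H]1[C@@H](OC(=O)c4ccccc4)C[C@@]2(C)[C@@H]3CCC(=O)[C@H]2[C@@H]3C1(C)C | intermediate
18 | tricyclic dibenzoate: benzoates on O1 and O2, C8 ketone | O=C(O[C@@H]1[C@@H](OC(=O)c4ccccc4)C[C@@]2(C)[C@@H]3CCC(=O)[C@H]2[C@@H]3C1(C)C)c5ccccc5 | intermediate
19 | potassium C7=C8 enolate of 18 | O=C(O[C@@H]1[C@@H](OC(=O)c4ccccc4)C[C@@]2(C)[C@@H]3CC=C([O-])[C@H]2[C@@H]3C1(C)C)c5ccccc5.[K+] | intermediate (not isolated)
20 | C7=C8 enol triflate (OTf on C8), dibenzoate | O=C(O[C@@H]1[C@@H](OC(=O)c4ccccc4)C[C@@]2(C)[C@@H]3CC=C(OS(=O)(=O)C(F)(F)F)[C@H]2[C@@H]3C1(C)C)c5ccccc5 | intermediate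
21 | C8-methyl C7=C8 alkene, dibenzoate | O=C(O[C@@H]1[C@@H](OC(=O)c4ccccc4)C[C@@]2(C)[C@@H]3CC=C(C)[C@H]2[C@@H]3C1(C)C)c5ccccc5 | intermediate
22 | enone dibenzoate: C6 ketone, C7=C8 with methyl on C8 | O=C(O[C@@H]1[C@@H](OC(=O)c4ccccc4)C[C@@]2(C)[C@@H]3C(=O)C=C(C)[C@H]2[C@@H]3C1(C)C)c5ccccc5 | intermediate
23 | enone diol: (1S,2S)-trans-diol, C6 ketone, C7=C8 | O[C@@H]1[C@@H](O)C[C@@]2(C)[C@@H]3C(=O)C=C(C)[C@H]2[C@@H]3C1(C)C | intermediate
24 | (S)-2-methylbutanoic acid | CC[C@H](C)C(=O)O | starting material
25 | C2 (S)-2-methylbutanoate of 23 with free C1 hydroxyl | O[C@@H]1[C@@H](OC(=O)[C@@H](C)CC)C[C@@]2(C)[C@@H]3C(=O)C=C(C)[C@H]2[C@@H]3C1(C)C | intermediate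
26 | angelic acid, (Z)-2-methylbut-2-enoic acid | C/C=C(/C)C(=O)O | starting material
27 | angelic 2,4,6-trichlorobenzoic anhydride | C/C=C(/C)C(=O)OC(=O)c1c(Cl)cc(Cl)cc1Cl | intermediate (not isolated)
28 | CNP0323606.1: C1 angelate, C2 (S)-2-methylbutanoate, C6 ketone, C7=C8 (methyl on C8); (1S,2S,4R,5R,9R,10S) in the numbering of the remarks | C/C=C(/C)C(=O)O[C@@H]1[C@@H](OC(=O)[C@@H](C)CC)C[C@@]2(C)[C@@H]3C(=O)C=C(C)[C@H]2[C@@H]3C1(C)C | target

**Totals and risks**

Total step count: 15. Longest linear sequence: 15 steps (1 to 28); compounds 4, 10, 24 and 26 enter as single reagents.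

Steps most likely to fail:

1. Step 8 (the proposed new method). Hydrogen-atom transfer to the shielded tetrasubstituted alkene may be too slow, or the tertiary radical may be reduced or disproportionate before chromium captures it, so that the ring does not close.

2. Step 4. The conjugated amide may be converted only sluggishly into the vinylketeniminium ion, or the auxiliary may discriminate poorly between the two faces, giving low enantiomeric purity. The fallback sets out from 5 and comes back at 9. Heating 5 with Et3N in toluene gives by 1,4-elimination the vinylketene F1, which undergoes the same crossed [2+2] cycloaddition, a reaction known for this very acid chloride. The product is the racemic ketone, that is 9 together with its enantiomer F2. Preparative chromatography on a chiral stationary phase then supplies 9, so absolute configuration comes from resolution and not from an auxiliary.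

3. Step 15. Acylation of the neopentyl C1 hydroxyl may be slow, and prolonged heating may cause Z-to-E isomerisation of the angeloyl unit or migration of the C2 ester. The fallback sets out from 25 and comes back at 28. The C1 hydroxyl is esterified with 2-[bis(2,2,2-trifluoroethoxy)phosphoryl]propanoic acid (EDC·HCl, DMAP, CH2Cl2, 40 °C), an acyl donor that has no alkene to isomerise and therefore tolerates forcing, to give the phosphonate ester F3. Still–Gennari olefination with acetaldehyde (KN(SiMe3)2, 18-crown-6, THF, −78 °C) then builds the Z-configured 2-methylbut-2-enoate on the molecule and gives 28.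

Further compounds
F1 | step 4 | vinylketene: (6E)-7,11-dimethyl-3-methylidenedodeca-1,6,10-trien-1-one | O=C=CC(=C)CC/C=C(\C)CCC=C(C)C
F2 | step 4 | (1S,5R,7R)-7-methyl-2-methylidene-7-(4-methylpent-3-en-1-yl)bicyclo[3.1.1]heptan-6-one, the enantiomer of 9 | CC(C)=CCC[C@]2(C)[C@H]3CCC(=C)[C@@H]2C3=O
F3 | step 15 | C1 2-[bis(2,2,2-trifluoroethoxy)phosphoryl]propanoate of 25 (phosphonate α-carbon not defined) | CC(C(=O)O[C@@H]1[C@@H](OC(=O)[C@@H](C)CC)C[C@@]2(C)[C@@H]3C(=O)C=C(C)[C@H]2[C@@H]3C1(C)C)P(=O)(OCC(F)(F)F)OCC(F)(F)F
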